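**Retrosynthetic overview**

1. Target ⇐ esterification of O-8 with (2R)-2-methylbutanoic acid and of O-9 with tigloyl chloride; the C-4 methyl comes from cuprate addition to a ring-B enone on its convex face.
2. The cis-decalin ⇐ intramolecular Stetter reaction: the C-9 aldehyde, as a carbene-bound acyl anion, attacks one enone β-carbon (C-10) of a prochiral 4,4-disubstituted cyclohexadienone. This closes ring A and sets C-5 and C-10 under control of C-7/C-8; the C-9 ketone is then reduced to the axial alcohol.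
3. The aldehyde side chain ⇐ enantioselective glyoxylate–ene reaction on a prenyl group (sets C-7 and C-8), then redox adjustment.
4. The prenyl dienone ⇐ cross-metathesis ⇐ oxidative dearomative allylation of p-cresol.
5. Ring order: ring B (from the arene) first, ring A second.

Assumption: the SMILES is read literally, so O-9 carries (E)-2-methylbut-2-enoate (tiglate) and O-8 carries (2R)-2-methylbutanoate.

Locants C-1 to C-10 in the comments follow eremophilane numbering: C-2 ketone, C-4 secondary methyl, C-5 angular methyl, C-7 isopropenyl, C-8 and C-9 acyloxy, C-10 ring-fusion CH. Ring B is C-1 to C-5 plus C-10; ring A is C-5 to C-10. The target is 4S,5R,7R,8R,9S,10S.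

**Step 1**
Reactants: 1 4-methylphenol (p-cresol); 2 allyltrimethylsilane
Product: 3 4-methyl-4-(prop-2-en-1-yl)cyclohexa-2,5-dien-1-one
Conditions: PhI(OAc)2 (1.2 equiv), 2 (4 equiv), (CF3)2CHOH/CH2Cl2, −10 °C → rt
Reagents that add atoms: none
Why: Oxidative dearomatisation (oxidative Hosomi–Sakurai allylation): the phenol is oxidised to a phenoxonium-type electrophile that the allylsilane traps at the para carbon, giving the quaternary carbon as part of a symmetric, achiral dienone.

**Step 2**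
Reactants: 3 4-methyl-4-(prop-2-en-1-yl)cyclohexa-2,5-dien-1-one; 4 2-methylbut-2-ene
Product: 5 4-methyl-4-(3-methylbut-2-en-1-yl)cyclohexa-2,5-dien-1-one
Conditions: second-generation Grubbs catalyst RuCl2(=CHPh)(H2IMes)(PCy3) (3 mol %), 4 as co-solvent, CH2Cl2, 40 °C, sealed
Reagents that add atoms: none
Why: Olefin cross-metathesis turns the terminal allyl group into a prenyl group, while the electron-poor, hindered dienone alkenes do not engage the ruthenium carbene; no stereocentre is formed.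

**Step 3**
Reactants: 5 4-methyl-4-(3-methylbut-2-en-1-yl)cyclohexa-2,5-dien-1-one; 6 ethyl glyoxylate
Product: 7 ethyl (2R,3R)-2-hydroxy-4-methyl-3-[(1-methyl-4-oxocyclohexa-2,5-dien-1-yl)methyl]pent-4-enoate
Conditions: 6 (1.1 equiv), [Cu{(R,R)-t-Bu-box}](SbF6)2 (10 mol %; t-Bu-box = 2,2'-(propane-2,2-diyl)bis(4-tert-butyl-4,5-dihydro-1,3-oxazole)), CH2Cl2, 0 °C → rt
Reagents that add atoms: none
Why: Enantioselective carbonyl–ene reaction: the glyoxylate chelated on divalent copper is attacked by the less substituted alkene carbon, with hydrogen transfer from the methyl cis to the vinylic hydrogen and the ester exo, which gives the 2,3-anti adduct and the isopropenyl group, and the (R,R) ligand (mirror image of the (S,S) complex that gives 2S adducts) fixes 2R and therefore 3R (C-8 and C-7); only 1.1 equiv of 6 is used so that the new isopropenyl group does not react again.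

**Step 4**
Reactants: 7 ethyl (2R,3R)-2-hydroxy-4-methyl-3-[(1-methyl-4-oxocyclohexa-2,5-dien-1-yl)methyl]pent-4-enoate
Product: 8 ethyl (2R,3R)-4-methyl-3-[(1-methyl-4-oxocyclohexa-2,5-dien-1-yl)methyl]-2-[(triethylsilyl)oxy]pent-4-enoate
Conditions: Et3SiCl, imidazole, DMF, 0 °C
Reagents that add atoms: chlorotriethylsilane, CC[Si](Cl)(CC)CC
Why: Silyl ether formation caps O-8 as a poor leaving group (needed for the carbene step, where a free hydroxyl would allow retro-benzoin cleavage and an acyloxy group would be eliminated) and removes the risk of oxa-Michael closure onto the dienone; no stereocentre changes.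

**Step 5**
Reactants: 8 ethyl (2R,3R)-4-methyl-3-[(1-methyl-4-oxocyclohexa-2,5-dien-1-yl)methyl]-2-[(triethylsilyl)oxy]pent-4-enoate
Product: 9 (2R,3R)-3-[(4-hydroxy-1-methylcyclohexa-2,5-dien-1-yl)methyl]-4-methyl-2-[(triethylsilyl)oxy]pent-4-en-1-ol
Conditions: i-Bu2AlH (4.5 equiv), CH2Cl2, −78 → 0 °C; aq. KNaC4H4O6 (potassium sodium tartrate)
Reagents that add atoms: none
Why: Exhaustive hydride reduction takes the ester to the primary alcohol and the dienone (by 1,2-addition) to the dienol, because a partial ester reduction cannot be selective next to the dienone; the dienol carbinol epimers converge in step 6.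

**Step 6**
Reactants: 9 (2R,3R)-3-[(4-hydroxy-1-methylcyclohexa-2,5-dien-1-yl)methyl]-4-methyl-2-[(triethylsilyl)oxy]pent-4-en-1-ol
Product: 10 (2R,3R)-4-methyl-3-[(1-methyl-4-oxocyclohexa-2,5-dien-1-yl)methyl]-2-[(triethylsilyl)oxy]pent-4-enal
Conditions: Dess–Martin periodinane (3 equiv), pyridine, CH2Cl2, 0 °C → rt
Reagents that add atoms: none
Why: Double Dess–Martin oxidation restores the dienone and gives the α-silyloxy aldehyde under buffered, non-epimerising conditions that also protect the acid-sensitive dienol.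

**Step 7 (key step)**
Reactants: 10 (2R,3R)-4-methyl-3-[(1-methyl-4-oxocyclohexa-2,5-dien-1-yl)methyl]-2-[(triethylsilyl)oxy]pent-4-enal
Product: 11 (2R,3R,4aR,8aS)-4a-methyl-3-(prop-1-en-2-yl)-2-[(triethylsilyl)oxy]-3,4,4a,8a-tetrahydronaphthalene-1,7(2H,8H)-dione
Conditions: 2-(pentafluorophenyl)-6,7-dihydro-5H-pyrrolo[2,1-c][1,2,4]triazol-2-ium tetrafluoroborate (20 mol %), i-Pr2NEt (20 mol %), toluene, 40 °C
Reagents that add atoms: none
Why: Intramolecular Stetter reaction with desymmetrisation: the triazolylidene turns the aldehyde carbon C-9 into an acyl-anion equivalent that adds 6-exo to an enone β-carbon (C-10) of the prochiral dienone on the face carrying the tether, which forces the cis ring fusion, and the chair transition state with isopropenyl and silyloxy equatorial and the spectator enone arm axial picks the diastereotopic arm that puts the angular methyl cis to the isopropenyl group (C-5 R, C-10 S); this cis-fused isomer is also the thermodynamic one at the two centres next to the new ketone.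

**Step 8**
Reactants: 11 (2R,3R,4aR,8aS)-4a-methyl-3-(prop-1-en-2-yl)-2-[(triethylsilyl)oxy]-3,4,4a,8a-tetrahydronaphthalene-1,7(2H,8H)-dione
Product: 12 (4aR,6R,7R,8S,8aS)-8-hydroxy-4a-methyl-6-(prop-1-en-2-yl)-7-[(triethylsilyl)oxy]-4a,5,6,7,8,8a-hexahydronaphthalen-2(1H)-one
Conditions: LiAlH(O-t-Bu)3 (1.2 equiv), THF, −78 → −30 °C
Reagents that add atoms: none
Why: Chemoselective hydride reduction under steric approach control: the saturated α-silyloxy ketone reacts before the conjugated enone, and because the axial α trajectory at C-9 is blocked by the axial C-4 carbon of ring B, hydride enters equatorially from the convex β face to give the axial 9S alcohol cis to O-8.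

**Step 9**
Reactants: 12 (4aR,6R,7R,8S,8aS)-8-hydroxy-4a-methyl-6-(prop-1-en-2-yl)-7-[(triethylsilyl)oxy]-4a,5,6,7,8,8a-hexahydronaphthalen-2(1H)-one; 13 (2E)-2-methylbut-2-enoyl chloride (tigloyl chloride)
Product: 14 (1S,2R,3R,4aR,8aS)-4a-methyl-7-oxo-3-(prop-1-en-2-yl)-2-[(triethylsilyl)oxy]-1,2,3,4,4a,7,8,8a-octahydronaphthalen-1-yl (2E)-2-methylbut-2-enoate
Conditions: 13 (3 equiv), pyridine, DMAP (0.3 equiv), CH2Cl2, 0 → 40 °C
Reagents that add atoms: none
Why: DMAP-catalysed acylation of the hindered axial alcohol under neutral conditions, so the neighbouring silyl group does not migrate; the E (tiglate) geometry is the stable one and no stereocentre is touched.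

**Step 10**
Reactants: 14 (1S,2R,3R,4aR,8aS)-4a-methyl-7-oxo-3-(prop-1-en-2-yl)-2-[(triethylsilyl)oxy]-1,2,3,4,4a,7,8,8a-octahydronaphthalen-1-yl (2E)-2-methylbut-2-enoate
Product: 17 (1S,2R,3R,4aR,5S,8aS)-2-hydroxy-4a,5-dimethyl-7-oxo-3-(prop-1-en-2-yl)decahydronaphthalen-1-yl (2E)-2-methylbut-2-enoate, via trimethylsilyl enol ether 15 (not isolated), via triethylsilyl-protected ketone 16 (not isolated)
Conditions: Me2CuLi (2 equiv, from MeLi and CuI), Me3SiCl, THF, −78 °C; then 1 M HCl, THF/MeOH, 0 °C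
Reagents that add atoms: lithium dimethylcuprate, [Li+].C[Cu-]C (made in the flask from methyllithium, [Li]C, and CuI)
Why: Cuprate conjugate addition to the ring-B enone: C-4 is axial on ring A, so its α face lies in the concave fold under ring A (axial H-7 and the axial O-9 ester), and methyl is delivered on the convex β face cis to the angular methyl (C-4 S), the trisubstituted tiglate being inert at −78 °C; the acidic work-up hydrolyses the silyl enol ether and removes the triethylsilyl group in the same operation.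

**Step 11**
Reactants: 17 (1S,2R,3R,4aR,5S,8aS)-2-hydroxy-4a,5-dimethyl-7-oxo-3-(prop-1-en-2-yl)decahydronaphthalen-1-yl (2E)-2-methylbut-2-enoate; 18 (2R)-2-methylbutanoic acid
Product: 19 (1S,2R,3R,4aR,5S,8aS)-4a,5-dimethyl-2-{[(2R)-2-methylbutanoyl]oxy}-7-oxo-3-(prop-1-en-2-yl)decahydronaphthalen-1-yl (2E)-2-methylbut-2-enoate
Conditions: 18 (2 equiv), DCC, DMAP (10 mol %), CH2Cl2, 0 °C → rt
Reagents that add atoms: none
Why: Steglich esterification of the equatorial C-8 alcohol; the acid's α-stereocentre is brought in from the chiral pool and is kept by the low DMAP loading and low temperature.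

**Compound list**

1 | 4-methylphenol (p-cresol) | Cc1ccc(O)cc1 | starting material
2 | allyltrimethylsilane | C=CC[Si](C)(C)C | starting material
3 | 4-methyl-4-(prop-2-en-1-yl)cyclohexa-2,5-dien-1-one | C=CCC1(C)C=CC(=O)C=C1 | intermediate
4 | 2-methylbut-2-ene | CC=C(C)C | starting material
5 | 4-methyl-4-(3-methylbut-2-en-1-yl)cyclohexa-2,5-dien-1-one | CC(C)=CCC1(C)C=CC(=O)C=C1 | intermediate
6 | ethyl glyoxylate (ethyl 2-oxoacetate) | CCOC(=O)C=O | starting material
7 | ethyl (2R,3R)-2-hydroxy-4-methyl-3-[(1-methyl-4-oxocyclohexa-2,5-dien-1-yl)methyl]pent-4-enoate | C=C(C)[C@@H](CC1(C)C=CC(=O)C=C1)[C@@H](O)C(=O)OCC | intermediate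
8 | ethyl (2R,3R)-4-methyl-3-[(1-methyl-4-oxocyclohexa-2,5-dien-1-yl)methyl]-2-[(triethylsilyl)oxy]pent-4-enoate | C=C(C)[C@@H](CC1(C)C=CC(=O)C=C1)[C@@H](O[Si](CC)(CC)CC)C(=O)OCC | intermediate
9 | (2R,3R)-3-[(4-hydroxy-1-methylcyclohexa-2,5-dien-1-yl)methyl]-4-methyl-2-[(triethylsilyl)oxy]pent-4-en-1-ol (cis/trans mixture at the ring carbinol) | C=C(C)[C@@H](CC1(C)C=CC(O)C=C1)[C@@H](O[Si](CC)(CC)CC)CO | intermediate
10 | (2R,3R)-4-methyl-3-[(1-methyl-4-oxocyclohexa-2,5-dien-1-yl)methyl]-2-[(triethylsilyl)oxy]pent-4-enal | C=C(C)[C@@H](CC1(C)C=CC(=O)C=C1)[C@@H](O[Si](CC)(CC)CC)C=O | intermediate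
11 | (2R,3R,4aR,8aS)-4a-methyl-3-(prop-1-en-2-yl)-2-[(triethylsilyl)oxy]-3,4,4a,8a-tetrahydronaphthalene-1,7(2H,8H)-dione | C=C(C)[C@H]1C[C@@]2(C)[C@H](CC(=O)C=C2)C(=O)[C@@H]1O[Si](CC)(CC)CC | intermediate
12 | (4aR,6R,7R,8S,8aS)-8-hydroxy-4a-methyl-6-(prop-1-en-2-yl)-7-[(triethylsilyl)oxy]-4a,5,6,7,8,8a-hexahydronaphthalen-2(1H)-one | C=C(C)[C@H]1C[C@@]2(C)[C@H](CC(=O)C=C2)[C@H](O)[C@@H]1O[Si](CC)(CC)CC | intermediate
13 | (2E)-2-methylbut-2-enoyl chloride (tigloyl chloride) | C/C=C(\C)C(Cl)=O | starting material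
14 | (1S,2R,3R,4aR,8aS)-4a-methyl-7-oxo-3-(prop-1-en-2-yl)-2-[(triethylsilyl)oxy]-1,2,3,4,4a,7,8,8a-octahydronaphthalen-1-yl (2E)-2-methylbut-2-enoate | C=C(C)[C@H]1C[C@@]2(C)[C@H](CC(=O)C=C2)[C@H](OC(=O)/C(C)=C/C)[C@@H]1O[Si](CC)(CC)CC | intermediate
15 | (1S,2R,3R,4aR,5S,8aS)-4a,5-dimethyl-3-(prop-1-en-2-yl)-2-[(triethylsilyl)oxy]-7-[(trimethylsilyl)oxy]-1,2,3,4,4a,5,8,8a-octahydronaphthalen-1-yl (2E)-2-methylbut-2-enoate (formed in the flask in step 10) | C=C(C)[C@H]1C[C@@]2(C)[C@H](CC(O[Si](C)(C)C)=C[C@@H]2C)[C@H](OC(=O)/C(C)=C/C)[C@@H]1O[Si](CC)(CC)CC | intermediate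
16 | (1S,2R,3R,4aR,5S,8aS)-4a,5-dimethyl-7-oxo-3-(prop-1-en-2-yl)-2-[(triethylsilyl)oxy]decahydronaphthalen-1-yl (2E)-2-methylbut-2-enoate (formed in the flask in step 10) | C=C(C)[C@H]1C[C@@]2(C)[C@H](CC(=O)C[C@@H]2C)[C@H](OC(=O)/C(C)=C/C)[C@@H]1O[Si](CC)(CC)CC | intermediate
17 | (1S,2R,3R,4aR,5S,8aS)-2-hydroxy-4a,5-dimethyl-7-oxo-3-(prop-1-en-2-yl)decahydronaphthalen-1-yl (2E)-2-methylbut-2-enoate | C=C(C)[C@H]1C[C@@]2(C)[C@H](CC(=O)C[C@@H]2C)[C@H](OC(=O)/C(C)=C/C)[C@@H]1O | intermediate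
18 | (2R)-2-methylbutanoic acid | CC[C@@H](C)C(=O)O | starting material
19 | (1S,2R,3R,4aR,5S,8aS)-4a,5-dimethyl-2-{[(2R)-2-methylbutanoyl]oxy}-7-oxo-3-(prop-1-en-2-yl)decahydronaphthalen-1-yl (2E)-2-methylbut-2-enoate (CNP0312791.1) | C=C(C)[C@H]1C[C@@]2(C)[C@H](CC(=O)C[C@@H]2C)[C@H](OC(=O)/C(C)=C/C)[C@@H]1OC(=O)[C@H](C)CC | target

**Totals and risks**

Total step count: 11. Longest linear sequence: 11 steps (1 → 19).

The three steps most likely to fail:

Step 7. The six-membered Stetter closure with an α-silyloxy aldehyde may be slow or may lose silanolate from the carbene adduct. The fallback sets out from 10: reductive ketyl–olefin cyclisation with SmI2 (THF, t-BuOH, −78 °C) joins the same two carbons through the same chair and should give mainly the equatorial C-9 alcohol (4aR,6R,7R,8R,8aS)-8-hydroxy-4a-methyl-6-(prop-1-en-2-yl)-7-[(triethylsilyl)oxy]-4a,5,6,7,8,8a-hexahydronaphthalen-2(1H)-one F3. Dess–Martin oxidation of F3 gives 11, where the route is rejoined.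

Step 3. The ene reaction may give the syn instead of the anti adduct, or low enantioselectivity, with this trisubstituted alkene. The fallback sets out from 5: a glyoxylate–ene reaction with a one-point-binding titanium catalyst made from (S)-BINOL and TiCl2(O-i-Pr)2, which is syn-selective for trisubstituted alkenes, should give ethyl (2S,3R)-2-hydroxy-4-methyl-3-[(1-methyl-4-oxocyclohexa-2,5-dien-1-yl)methyl]pent-4-enoate F1 with the correct C-7 centre. Mitsunobu inversion at C-2 (4-nitrobenzoic acid, PPh3, DIAD) gives ethyl (2R,3R)-4-methyl-3-[(1-methyl-4-oxocyclohexa-2,5-dien-1-yl)methyl]-2-[(4-nitrobenzoyl)oxy]pent-4-enoate F2, and ethanolysis (K2CO3, EtOH) comes back to the route at 7.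

Step 10. The cuprate may enter on the α face and give the C-4 epimer. The fallback sets out from 14: the same cuprate/Me3SiCl addition is stopped at the silyl enol ether, here the C-4 epimer (1S,2R,3R,4aR,5R,8aS)-4a,5-dimethyl-3-(prop-1-en-2-yl)-2-[(triethylsilyl)oxy]-7-[(trimethylsilyl)oxy]-1,2,3,4,4a,5,8,8a-octahydronaphthalen-1-yl (2E)-2-methylbut-2-enoate F4. Saegusa–Ito dehydrogenation with Pd(OAc)2 in MeCN gives the 4-methyl enone (1S,2R,3R,4aS,8aS)-4a,5-dimethyl-7-oxo-3-(prop-1-en-2-yl)-2-[(triethylsilyl)oxy]-1,2,3,4,4a,7,8,8a-octahydronaphthalen-1-yl (2E)-2-methylbut-2-enoate F5. Conjugate reduction with [(Ph3P)CuH]6 then delivers hydride on the face the cuprate used, leaving the methyl β, and comes back to the route at 16, which the acid treatment of step 10 converts into 17.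

**Further compounds**

F1 | step 3 | ethyl (2S,3R)-2-hydroxy-4-methyl-3-[(1-methyl-4-oxocyclohexa-2,5-dien-1-yl)methyl]pent-4-enoate | C=C(C)[C@@H](CC1(C)C=CC(=O)C=C1)[C@H](O)C(=O)OCC
F2 | step 3 | ethyl (2R,3R)-4-methyl-3-[(1-methyl-4-oxocyclohexa-2,5-dien-1-yl)methyl]-2-[(4-nitrobenzoyl)oxy]pent-4-enoate | C=C(C)[C@@H](CC1(C)C=CC(=O)C=C1)[C@@H](OC(=O)c1ccc(cc1)[N+](=O)[O-])C(=O)OCC
F3 | step 7 | (4aR,6R,7R,8R,8aS)-8-hydroxy-4a-methyl-6-(prop-1-en-2-yl)-7-[(triethylsilyl)oxy]-4a,5,6,7,8,8a-hexahydronaphthalen-2(1H)-one | C=C(C)[C@H]1C[C@@]2(C)[C@H](CC(=O)C=C2)[C@@H](O)[C@@H]1O[Si](CC)(CC)CC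
F4 | step 10 | (1S,2R,3R,4aR,5R,8aS)-4a,5-dimethyl-3-(prop-1-en-2-yl)-2-[(triethylsilyl)oxy]-7-[(trimethylsilyl)oxy]-1,2,3,4,4a,5,8,8a-octahydronaphthalen-1-yl (2E)-2-methylbut-2-enoate | C=C(C)[C@H]1C[C@@]2(C)[C@H](CC(O[Si](C)(C)C)=C[C@H]2C)[C@H](OC(=O)/C(C)=C/C)[C@@H]1O[Si](CC)(CC)CC
F5 | step 10 | (1S,2R,3R,4aS,8aS)-4a,5-dimethyl-7-oxo-3-(prop-1-en-2-yl)-2-[(triethylsilyl)oxy]-1,2,3,4,4a,7,8,8a-octahydronaphthalen-1-yl (2E)-2-methylbut-2-enoate | C=C(C)[C@H]1C[C@@]2(C)[C@H](CC(=O)C=C2C)[C@H](OC(=O)/C(C)=C/C)[C@@H]1O[Si](CC)(CC)CC
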